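**Retrosynthetic overview** (germacrane numbering: lactone C12(=O)–O–C8, exocyclic C11=C13, ester on C6, hydroxyls on C2 and C9, Z-olefins C1=C10 and C4=C5)
1. Ring A (ten-membered) is closed last at C9–C10 by a Nozaki–Hiyama–Kishi reaction that also sets C9; the C6 ester C–O bond is made just before, on the open-chain precursor.
2. C6–C7 comes from an indium Barbier union of a C8-chiral 3-(bromomethyl)butenolide (ring B) with a Z-hydroxy-enal released from a dihydropyran acetal; C8 controls C7 and C6.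
3. Ring B is made first, by the key lactone C–O bond: a catalytic enantioselective 1,4-bromolactonization of an achiral 2-methylidene-3-enoic acid, which sets C8 and unveils the allyl bromide.
4. The dihydropyran (C2 stereocentre, Z-C4=C5 locked by the ring) comes from an asymmetric hetero-Diels–Alder reaction of (Z)-3-iodobut-2-enal, whose iodoalkene is the future Z-C1=C10.
5. Ring order: B (lactone) → temporary pyran (opened in the Barbier step) → A (carbocycle).

Assumption: the catalyst or ligand enantiomers named in steps 3 and 7 are those expected to give the stated facial sense; if a first run shows the mirror sense, the other enantiomer (or pseudo-enantiomer) is used and nothing else changes.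

**Step 1**
Reactants: 1 ethyl 2-(bromomethyl)prop-2-enoate; 2 triethyl phosphite
Product: 3 ethyl 2-[(diethoxyphosphoryl)methyl]prop-2-enoate
Conditions: neat, 100 °C, 3 h, EtBr distilled off
Reagents that add atoms: none
Why: Michaelis–Arbuzov reaction, in which the allylic bromide alkylates phosphorus and bromide dealkylates the phosphonium salt (direct and allylic attack give the same phosphonate; no stereocentre).

**Step 2**
Reactants: 3 ethyl 2-[(diethoxyphosphoryl)methyl]prop-2-enoate; 4 2,2-dimethoxyacetaldehyde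
Product: 6 (3E)-5,5-dimethoxy-2-methylidenepent-3-enoic acid, via diene ethyl ester 5 (not isolated)
Conditions: LiOH·H2O (1.1 equiv), THF–H2O, 0 → 23 °C; then LiOH·H2O (1.5 equiv), 23 °C; 1 M HCl to pH 4, 0 °C
Reagents that add atoms: lithium hydroxide, [Li+].[OH-]
Why: Horner–Wadsworth–Emmons olefination of the allylic phosphonate anion gives the (E)-2-alkoxycarbonyl-1,3-diene, which is saponified in the same flask before it can dimerise.

**Step 3**
Reactants: 6 (3E)-5,5-dimethoxy-2-methylidenepent-3-enoic acid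
Product: 7 (5R)-3-(bromomethyl)-5-(dimethoxymethyl)furan-2(5H)-one
Conditions: N-bromosuccinimide (1.1 equiv), quinidine-derived amino-thiocarbamate catalyst (10 mol %), toluene–CHCl3 (2:1), −60 °C, dark
Reagents that add atoms: N-bromosuccinimide, O=C1CCC(=O)N1Br
Why: Proposed new method: a catalytic enantioselective vinylogous (1,4-) bromolactonization in which the bifunctional amine–thiocarbamate ion-pairs with the acid and, through sulfur, hands Br+ from N-bromosuccinimide to the terminal methylidene carbon while the carboxylate oxygen closes onto C4 of the s-trans diene (within five-ring reach), so the lactone C–O bond, ring B and the 5R centre (future C8) form at once and the allyl bromide for step 8 is unveiled (a 1,2-adduct, if formed, is the allylic isomer and gives the same allylindium); the closest known reactions are amino-thiocarbamate-catalysed asymmetric bromolactonizations of alkenoic acids and the 1,4-bromolactonization of conjugated enynes.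

**Step 4**
Reactants: 8 1,1-diethoxy-3-methylbut-2-ene
Product: 9 (1E)-1-ethoxy-3-methylbuta-1,3-diene
Conditions: KHSO4 (1 mol %), 150 °C, EtOH then product distilled
Reagents that add atoms: none
Why: Acid-catalysed 1,4-elimination of ethanol from the allylic acetal (oxocarbenium ion, loss of a γ-proton) gives the E-alkoxydiene.

**Step 5**
Reactants: 10 but-2-yn-1-ol
Product: 12 (2Z)-3-iodobut-2-en-1-ol, via sodium alkenylaluminate 11 (not isolated)
Conditions: NaAlH2(OCH2CH2OCH3)2, THF, 0 → 23 °C; then I2, −78 °C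
Reagents that add atoms: iodine, II; sodium bis(2-methoxyethoxy)aluminium dihydride, [Na+].[AlH2-](OCCOC)OCCOC (its metal atoms and alkoxy groups stay only in 11)
Why: Hydroxyl-directed trans-hydroalumination puts aluminium on C3 cis to the CH2O group in a cyclic aluminate, and iodinolysis with retention gives the Z-iodoalkene that becomes C1=C10.

**Step 6**
Reactants: 12 (2Z)-3-iodobut-2-en-1-ol
Product: 13 (2Z)-3-iodobut-2-enal
Conditions: PhI(OAc)2 (1.1 equiv), TEMPO (10 mol %), CH2Cl2, 23 °C, dark; used at once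
Reagents that add atoms: none
Why: Nitroxyl-catalysed oxidation of the allylic alcohol under neutral conditions keeps the Z geometry.

**Step 7**
Reactants: 13 (2Z)-3-iodobut-2-enal; 9 (1E)-1-ethoxy-3-methylbuta-1,3-diene
Product: 14 (2R,6S)-2-ethoxy-6-[(1Z)-2-iodoprop-1-en-1-yl]-4-methyl-5,6-dihydro-2H-pyran
Conditions: [CrCl(L)] (5 mol %; trivalent chromium; L = Schiff-base dianion from (1S,2R)-1-aminoindan-2-ol and 3-(1-adamantyl)-2-hydroxy-5-methylbenzaldehyde), 4 Å MS, neat, 23 °C
Reagents that add atoms: none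
Why: Enantioselective hetero-Diels–Alder reaction in which the chiral chromium Lewis acid binds the aldehyde and the diene terminus adds to its Si face through an endo transition state, giving the cis-2,6 acetal with 6S (future C2) and fixing the future C4=C5 olefin as Z inside the ring.

**Step 8**
Reactants: 14 (2R,6S)-2-ethoxy-6-[(1Z)-2-iodoprop-1-en-1-yl]-4-methyl-5,6-dihydro-2H-pyran; 7 (5R)-3-(bromomethyl)-5-(dimethoxymethyl)furan-2(5H)-one
Product: 16 (4S,5R)-4-[(1R,2Z,5S,6Z)-1,5-dihydroxy-7-iodo-3-methylocta-2,6-dien-1-yl]-5-(dimethoxymethyl)-3-methylideneoxolan-2-one, via lactol 15 (not isolated)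
Conditions: HCl (5 mol %), THF–H2O (3:1), 0 °C, 30 min; then 7, In powder (1.5 equiv), 23 °C
Reagents that add atoms: water, O
Why: Aqueous Barbier allylation in which mild acid opens the allylic acetal to the lactol/Z-hydroxy-enal and the allylindium from 7 adds through its γ-carbon in a chair transition state, anti to the C8 substituent (7,8-trans) and with the ring-fixed E-type allyl geometry (6,7-anti), which sets 7S and 6R and restores the exocyclic methylidene.

**Step 9**
Reactants: 16 (4S,5R)-4-[(1R,2Z,5S,6Z)-1,5-dihydroxy-7-iodo-3-methylocta-2,6-dien-1-yl]-5-(dimethoxymethyl)-3-methylideneoxolan-2-one; 17 (2R)-2-methylbutanoic acid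
Product: 19 (1R,2Z,5S,6Z)-1-[(2R,3S)-2-(dimethoxymethyl)-4-methylidene-5-oxooxolan-3-yl]-7-iodo-3-methyl-5-[(triethylsilyl)oxy]octa-2,6-dien-1-yl (2R)-2-methylbutanoate, via C2 triethylsilyl ether 18 (not isolated)
Conditions: Et3SiCl (1.05 equiv), imidazole, CH2Cl2, −40 °C; then 17, iPrN=C=NiPr, DMAP (10 mol %), 0 → 23 °C
Reagents that add atoms: chlorotriethylsilane, CC[Si](Cl)(CC)CC
Why: The less hindered C2 hydroxyl (CH2 neighbour) is silylated before the C6 hydroxyl (next to the ring carbon), and Steglich esterification then acylates C6–OH with retention at C6 and at the acid's α-carbon.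

**Step 10**
Reactants: 19 (1R,2Z,5S,6Z)-1-[(2R,3S)-2-(dimethoxymethyl)-4-methylidene-5-oxooxolan-3-yl]-7-iodo-3-methyl-5-[(triethylsilyl)oxy]octa-2,6-dien-1-yl (2R)-2-methylbutanoate
Product: 20 (1R,2Z,5S,6Z)-1-[(2R,3S)-2-formyl-4-methylidene-5-oxooxolan-3-yl]-5-hydroxy-7-iodo-3-methylocta-2,6-dien-1-yl (2R)-2-methylbutanoate
Conditions: 0.5 M HCl, THF–H2O (4:1), 23 °C; used crude
Reagents that add atoms: water, O
Why: Acid hydrolysis unmasks the C9 aldehyde from the dimethyl acetal and removes the silyl ether in one operation, without touching any stereocentre.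

**Step 11**
Reactants: 20 (1R,2Z,5S,6Z)-1-[(2R,3S)-2-formyl-4-methylidene-5-oxooxolan-3-yl]-5-hydroxy-7-iodo-3-methylocta-2,6-dien-1-yl (2R)-2-methylbutanoate
Product: 21 (1(10)Z,4Z)-(2S,6R,7S,8R,9R)-2,9-dihydroxy-6-{[(2R)-2-methylbutanoyl]oxy}germacra-1(10),4,11(13)-trien-12,8-olide (CNP0176600.1)
Conditions: CrCl2 (6 equiv), N-[2-(4-tert-butyl-4,5-dihydro-1,3-oxazol-2-yl)-6-methylphenyl]methanesulfonamide (6.6 equiv; the enantiomer required for 9R, chosen by trial), Et3N (6.6 equiv), NiCl2 (0.2 equiv), THF, 23 °C, 20 added over 12 h to 0.003 M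
Reagents that add atoms: none
Why: Nozaki–Hiyama–Kishi macrocyclization in which the Z-alkenyl iodide is turned (zerovalent nickel, then divalent chromium) into an alkenylchromium species with retention and adds to the C9 aldehyde at high dilution to close ring A, the chiral sulfonamide–chromium complex directing Re-face attack to give the 9R (8,9-threo) carbinol against the weak Felkin bias of the α-acyloxy aldehyde.

**Compound list**
1 | ethyl 2-(bromomethyl)prop-2-enoate | C=C(CBr)C(=O)OCC | starting material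
2 | triethyl phosphite | CCOP(OCC)OCC | starting material
3 | ethyl 2-[(diethoxyphosphoryl)methyl]prop-2-enoate | C=C(CP(=O)(OCC)OCC)C(=O)OCC | intermediate
4 | 2,2-dimethoxyacetaldehyde | COC(OC)C=O | starting material
5 | ethyl (3E)-5,5-dimethoxy-2-methylidenepent-3-enoate | CCOC(=O)C(=C)/C=C/C(OC)OC | intermediate
6 | (3E)-5,5-dimethoxy-2-methylidenepent-3-enoic acid | OC(=O)C(=C)/C=C/C(OC)OC | intermediate
7 | (5R)-3-(bromomethyl)-5-(dimethoxymethyl)furan-2(5H)-one | O=C1O[C@@H](C(OC)OC)C=C1CBr | intermediate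
8 | 1,1-diethoxy-3-methylbut-2-ene | CCOC(OCC)C=C(C)C | starting material
9 | (1E)-1-ethoxy-3-methylbuta-1,3-diene | CCO/C=C/C(C)=C | intermediate
10 | but-2-yn-1-ol | CC#CCO | starting material
11 | sodium 2,2-bis(2-methoxyethoxy)-3-methyl-2,5-dihydro-1,2-oxaluminol-2-uide (cyclic Z-alkenylaluminate) | [Na+].CC1=CCO[Al-]1(OCCOC)OCCOC | intermediate
12 | (2Z)-3-iodobut-2-en-1-ol | OC/C=C(/C)I | intermediate
13 | (2Z)-3-iodobut-2-enal | O=C/C=C(/C)I | intermediate
14 | (2R,6S)-2-ethoxy-6-[(1Z)-2-iodoprop-1-en-1-yl]-4-methyl-5,6-dihydro-2H-pyran | CCO[C@H]1C=C(C)C[C@@H](/C=C(/C)I)O1 | intermediate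
15 | (6S)-6-[(1Z)-2-iodoprop-1-en-1-yl]-4-methyl-5,6-dihydro-2H-pyran-2-ol (lactol, both anomers) | OC1C=C(C)C[C@@H](/C=C(/C)I)O1 | intermediate
16 | (4S,5R)-4-[(1R,2Z,5S,6Z)-1,5-dihydroxy-7-iodo-3-methylocta-2,6-dien-1-yl]-5-(dimethoxymethyl)-3-methylideneoxolan-2-one | C=C1C(=O)O[C@@H](C(OC)OC)[C@@H]1[C@H](O)/C=C(/C)C[C@H](O)/C=C(/C)I | intermediate
17 | (2R)-2-methylbutanoic acid | CC[C@@H](C)C(=O)O | starting material
18 | (4S,5R)-5-(dimethoxymethyl)-4-[(1R,2Z,5S,6Z)-1-hydroxy-7-iodo-3-methyl-5-[(triethylsilyl)oxy]octa-2,6-dien-1-yl]-3-methylideneoxolan-2-one | C=C1C(=O)O[C@@H](C(OC)OC)[C@@H]1[C@H](O)/C=C(/C)C[C@H](O[Si](CC)(CC)CC)/C=C(/C)I | intermediate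
19 | (1R,2Z,5S,6Z)-1-[(2R,3S)-2-(dimethoxymethyl)-4-methylidene-5-oxooxolan-3-yl]-7-iodo-3-methyl-5-[(triethylsilyl)oxy]octa-2,6-dien-1-yl (2R)-2-methylbutanoate | C=C1C(=O)O[C@@H](C(OC)OC)[C@@H]1[C@H](OC(=O)[C@H](C)CC)/C=C(/C)C[C@H](O[Si](CC)(CC)CC)/C=C(/C)I | intermediate
20 | (1R,2Z,5S,6Z)-1-[(2R,3S)-2-formyl-4-methylidene-5-oxooxolan-3-yl]-5-hydroxy-7-iodo-3-methylocta-2,6-dien-1-yl (2R)-2-methylbutanoate | C=C1C(=O)O[C@@H](C=O)[C@@H]1[C@H](OC(=O)[C@H](C)CC)/C=C(/C)C[C@H](O)/C=C(/C)I | intermediate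
21 | (1(10)Z,4Z)-(2S,6R,7S,8R,9R)-2,9-dihydroxy-6-{[(2R)-2-methylbutanoyl]oxy}germacra-1(10),4,11(13)-trien-12,8-olide (CNP0176600.1) | C=C1C(=O)O[C@@H]2[C@@H]1[C@H](OC(=O)[C@H](C)CC)/C=C(/C)C[C@H](O)/C=C(/C)[C@H]2O | target

**Totals**
Total step count: 11. Longest linear sequence: 7 (steps 5–11; the branch through steps 1–3 and then 8–11 is also 7).

**Three steps most likely to fail**

Step 3, the new bromolactonization, may give low enantiomeric excess or mainly non-productive bromination. The fallback uses only known reactions, sets out from 4 and comes back at 7. Catalytic asymmetric vinylation of 4 (Zn(CH=CH2)2, (+)-3-exo-morpholinoisoborneol) gives (2R)-1,1-dimethoxybut-3-en-2-ol F1. Steglich esterification with commercial 2-(bromomethyl)acrylic acid gives (2R)-1,1-dimethoxybut-3-en-2-yl 2-(bromomethyl)prop-2-enoate F2. Ring-closing metathesis (second-generation Grubbs catalyst, toluene, 80 °C) closes F2 to 7.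

Step 8, the Barbier union, may give the wrong carbinol configuration at C6. The fallback sets out from 14 and 7 and comes back at 19. If the coupling gives mainly (4S,5R)-4-[(1S,2Z,5S,6Z)-1,5-dihydroxy-7-iodo-3-methylocta-2,6-dien-1-yl]-5-(dimethoxymethyl)-3-methylideneoxolan-2-one F3, its C2 hydroxyl is silylated (Et3SiCl, imidazole) to the C2 triethylsilyl ether of the 6-epimer F4. C6 is then esterified with inversion by a Mitsunobu reaction with 17 (PPh3, DIAD), which gives 19 directly.

Step 11, the macrocyclization, may close the ring poorly or give the 9-epimer. The fallback sets the C9 centre by ketone reduction instead; it sets out from 20 and comes back at 21. Silylation of 20 gives the C2 triethylsilyl ether of the seco-aldehyde F5. A ligand-free chromium/nickel cyclization (CrCl2, NiCl2, DMSO) gives the macrocyclic C9-epimeric alcohols (C2 silyl ether) F6. Dess–Martin oxidation gives the macrocyclic 9-ketone (C2 silyl ether) F7. Corey–Bakshi–Shibata reduction (oxazaborolidine, catecholborane) gives the 9R alcohol, the C2 triethylsilyl ether of the target F8, and HF·pyridine then gives 21.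

**Further compounds**
F1 | step 3 | (2R)-1,1-dimethoxybut-3-en-2-ol | C=C[C@@H](O)C(OC)OC
F2 | step 3 | (2R)-1,1-dimethoxybut-3-en-2-yl 2-(bromomethyl)prop-2-enoate | C=C[C@@H](OC(=O)C(=C)CBr)C(OC)OC
F3 | step 8 | (4S,5R)-4-[(1S,2Z,5S,6Z)-1,5-dihydroxy-7-iodo-3-methylocta-2,6-dien-1-yl]-5-(dimethoxymethyl)-3-methylideneoxolan-2-one | C=C1C(=O)O[C@@H](C(OC)OC)[C@@H]1[C@@H](O)/C=C(/C)C[C@H](O)/C=C(/C)I
F4 | step 8 | (4S,5R)-5-(dimethoxymethyl)-4-[(1S,2Z,5S,6Z)-1-hydroxy-7-iodo-3-methyl-5-[(triethylsilyl)oxy]octa-2,6-dien-1-yl]-3-methylideneoxolan-2-one | C=C1C(=O)O[C@@H](C(OC)OC)[C@@H]1[C@@H](O)/C=C(/C)C[C@H](O[Si](CC)(CC)CC)/C=C(/C)I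
F5 | step 11 | (1R,2Z,5S,6Z)-1-[(2R,3S)-2-formyl-4-methylidene-5-oxooxolan-3-yl]-7-iodo-3-methyl-5-[(triethylsilyl)oxy]octa-2,6-dien-1-yl (2R)-2-methylbutanoate | C=C1C(=O)O[C@@H](C=O)[C@@H]1[C@H](OC(=O)[C@H](C)CC)/C=C(/C)C[C@H](O[Si](CC)(CC)CC)/C=C(/C)I
F6 | step 11 | C9-epimeric mixture of the 2-O-triethylsilyl ether of 21 | C=C1C(=O)O[C@@H]2[C@@H]1[C@H](OC(=O)[C@H](C)CC)/C=C(/C)C[C@H](O[Si](CC)(CC)CC)/C=C(/C)C2O
F7 | step 11 | 9-oxo analogue of 21 as its 2-O-triethylsilyl ether | C=C1C(=O)O[C@@H]2[C@@H]1[C@H](OC(=O)[C@H](C)CC)/C=C(/C)C[C@H](O[Si](CC)(CC)CC)/C=C(/C)C2=O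
F8 | step 11 | 2-O-triethylsilyl ether of 21 (9R) | C=C1C(=O)O[C@@H]2[C@@H]1[C@H](OC(=O)[C@H](C)CC)/C=C(/C)C[C@H](O[Si](CC)(CC)CC)/C=C(/C)[C@H]2O
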